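What I wanted to know before repeating this flask was whether it still moves at the asked time and, if not, how the starting material ends up shared.

starting material 12 mM; reagent 18.0 mM; time 40 h

    starting material ⇌ intermediate B (K1 = 1.4, k1 = 0.013 min⁻¹)
    starting material + reagent ⇌ intermediate A (K2 = 16 M⁻¹, k2 = 12 M⁻¹ min⁻¹)
    starting material ⇌ product (K3 = 0.12, k3 = 0.022 min⁻¹)

- at 40 h, what has stopped the reaction, if anything has (it is still moving / all of the starting material has reacted / forward and back rates have come level / the reagent has run out first)
- part of the starting material gone at 40 h
- the product standing at 40 h, as a percentage of the starting material charged
- the intermediate B standing at 40 h, as a percentage of the starting material charged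

- the reaction counts as stopped when no species that holds the starting material changes by six tenths of a point or more over the second half of the time
- what has gone from starting material into another species counts as reacted, even if it can come back
- run time (flask): 40 h

1. I first compared times. The exchange between starting material and intermediate B relaxes with a half-life of 0.518 h, both ways together, and the exchange with product is quicker at 0.0563 h. Binding to intermediate A has a forward half-life of 0.053 h. The run lasts 77.2 of the longer relaxation half-lives, so I treated each step as level, an equilibrium.

2. I counted free starting material as one part. Intermediate B then stands at 1.4 parts and product at 0.12 parts. Intermediate A stands at w parts, where w is the binding constant times the reagent. I held the reagent at its charge, which gives w = 0.288 and overstates it slightly.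

3. Product weighs less than either of the other two, so the contest lies between intermediate B's weight and w. I named their ratio r, the intermediate B standing per intermediate A at level, and reckoned r = 4.86.

4. Summing the parts left 35.6% free. That meant 64.4% gone, 49.8% intermediate B and 4.27% product.

The forecast stood slightly apart from my figures, with forward and back rates have come level, 64.2% gone, 4.3% product and 50.2% intermediate B, saying “the system is fully at equilibrium”.

The flask gave forward and back rates have come level, with 64.2% gone, 4.30% product and 50.2% intermediate B. Intermediate B stood at 49.6% after 4.00 h, still 0.60 percentage points below the 50.2% it held at 40.0 h. Against my r of 4.86, this flask read 5.20 intermediate B per intermediate A. With 72 mM of reagent, r becomes 1.22; that neighbouring flask held 38.7% intermediate B and 30.3% intermediate A at 40.0 h, a reading of 1.28.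

The constants are made up; the result is computed.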